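**Retrosynthetic overview**

1. Target 16 ⇒ ynone 13 by formal hydration of C≡C (through an enaminone) and loss of two MOM groups; the CH2–C(=O) unit next to ring B is carried as an alkyne.
2. 13 ⇒ cut the bond between ring A C1 and its carbonyl carbon: aryllithium 11 (C1–Li, from bromide 5) plus the non-enolisable alkynyl N-methoxy-N-methylamide 10, which holds the whole ring B/C3 half.
3. Enabling feature: the acyl-bearing C1 of ring A lies ortho to the C2 methoxy and para to the C4 oxygen, which is the bromine position of commercial 4-bromo-3-methoxyphenol. The methylated C2 oxygen cannot add to the ynone (no flavone), and C3, between the two ring A oxygens, is the most acidic ring C–H and takes the prenyl group.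
4. 5 ⇒ 4-bromo-3-methoxyphenol 1 (MOM ether, then deprotonation and prenylation at C3); 10 ⇒ 4-iodophenol 6 (MOM ether, Sonogashira coupling with propiolic acid, amidation).
5. Rings: none is built; benzene rings A and B are both bought, and only the three-carbon bridge between them is made.

Key step: step 6

Assumption: the target is treated as the diketo tautomer of the given SMILES; it equilibrates with the chelated enol, which affects no step; compounds 1, 3, 6 and 8 are taken as commercial.

**Route**

Step 1
Reactants: 1 4-bromo-3-methoxyphenol
Product: 2 1-bromo-2-methoxy-4-(methoxymethoxy)benzene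
Conditions: NaH, MOMCl, THF–DMF, 0 °C → rt
Reagents that add atoms: chloromethyl methyl ether, COCCl
Why: Williamson-type O-alkylation of the sodium phenoxide with the reactive α-chloro ether (MOM protection) should be clean, and the acetal ether later directs the ring deprotonation.

Step 2
Reactants: 2 1-bromo-2-methoxy-4-(methoxymethoxy)benzene; 3 1-bromo-3-methylbut-2-ene (prenyl bromide)
Product: 5 1-bromo-2-methoxy-4-(methoxymethoxy)-3-(3-methylbut-2-en-1-yl)benzene, via aryllithium 4 (not isolated)
Conditions: LDA, THF, −78 °C; then CuBr·SMe2 (10 mol %), 3, −78 → 0 °C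
Reagents that add atoms: none
Why: Directed ortho-metalation: the C–H between the methoxy and the MOM ether is the most acidic ring position and the amide base should remove it without touching the C–Br bond, after which copper-catalysed allylic substitution on prenyl bromide should occur at the primary carbon (SN2).

Step 3
Reactants: 6 4-iodophenol
Product: 7 1-iodo-4-(methoxymethoxy)benzene
Conditions: NaH, MOMCl, THF–DMF, 0 °C → rt
Reagents that add atoms: chloromethyl methyl ether, COCCl
Why: The same Williamson-type MOM protection as in step 1; the aryl iodide is inert to these conditions.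

Step 4
Reactants: 7 1-iodo-4-(methoxymethoxy)benzene; 8 propiolic acid
Product: 9 3-[4-(methoxymethoxy)phenyl]prop-2-ynoic acid
Conditions: Pd(PPh3)4 (5 mol %), DBU (2.4 equiv), DMSO, rt; then cold dilute HCl to pH 3
Reagents that add atoms: none
Why: Copper-free Sonogashira coupling of the aryl iodide with propiolic acid as its amidinium carboxylate; at room temperature the arylpropiolate should not lose CO2.

Step 5
Reactants: 9 3-[4-(methoxymethoxy)phenyl]prop-2-ynoic acid
Product: 10 N-methoxy-3-[4-(methoxymethoxy)phenyl]-N-methylprop-2-ynamide
Conditions: MeNH(OMe)·HCl, EDC·HCl, N-methylmorpholine, CH2Cl2, 0 °C → rt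
Reagents that add atoms: N,O-dimethylhydroxylamine hydrochloride, CNOC.Cl
Why: Carbodiimide-mediated amide coupling (Weinreb amide formation); the weakly nucleophilic amine should acylate at nitrogen and not add to the triple bond at this temperature.

Step 6
Reactants: 5 1-bromo-2-methoxy-4-(methoxymethoxy)-3-(3-methylbut-2-en-1-yl)benzene; 10 N-methoxy-3-[4-(methoxymethoxy)phenyl]-N-methylprop-2-ynamide
Product: 13 1-[2-methoxy-4-(methoxymethoxy)-3-(3-methylbut-2-en-1-yl)phenyl]-3-[4-(methoxymethoxy)phenyl]prop-2-yn-1-one, via aryllithium 11 (not isolated), via lithium hemiaminal adduct 12 (not isolated)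
Conditions: 5, n-BuLi, THF, −78 °C, 20 min; then 10, −78 °C; quench at −78 °C with AcOH in THF, then water
Reagents that add atoms: none
Why: Bromine–lithium exchange at C1 of 5 should be faster at −78 °C than any deprotonation and gives aryllithium 11, held by the neighbouring C2 methoxy oxygen; 11 adds to the amide carbonyl of 10 and lithium is chelated between the alkoxide and the N-methoxy oxygen (12), so the ketone is released only on the quench and cannot take up a second aryl group. The closest known reaction type is the Weinreb ketone synthesis in its ynone form (organolithium plus alkynyl N-methoxy-N-methylamide). No ring is closed and no stereocentre is formed. The step needs site selectivity on ring A, 1,2- over 1,4-addition and freedom from proton transfer: the site is fixed by the bromine of 1 (ortho to the C2 methoxy, para to the C4 oxygen), the hard aryllithium attacks the carbonyl carbon while the electron-rich 4-alkoxyphenyl group makes the alkyne terminus a poor acceptor, and the acyl donor has no acidic hydrogen because the CH2–C(=O) unit of the target is carried as C≡C. This one bond formation assembles the whole C21 skeleton with the complete ring A substitution pattern from two fragments of about half its size. The cold acidic quench keeps the released N,O-dimethylhydroxylamine protonated so that it should not add to the ynone.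

Step 7
Reactants: 13 1-[2-methoxy-4-(methoxymethoxy)-3-(3-methylbut-2-en-1-yl)phenyl]-3-[4-(methoxymethoxy)phenyl]prop-2-yn-1-one
Product: 16 1-[4-hydroxy-2-methoxy-3-(3-methylbut-2-en-1-yl)phenyl]-3-(4-hydroxyphenyl)propane-1,3-dione, via diethylaminoenone 14 (not isolated), via bis-MOM diketone 15 (not isolated)
Conditions: Et2NH, MeOH, rt; then 3 M aq. HCl, MeOH–THF, rt → 45 °C
Reagents that add atoms: water, O
Why: Aza-Michael addition of diethylamine to the ynone gives the vinylogous amide, whose acid hydrolysis is the net hydration to the open-chain 1,3-diketone (the methylated C2 oxygen cannot close a flavone), and the same methanolic HCl should cleave both MOM acetals under the mild conditions customary for phenols next to a prenyl group.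

**Compound list**

1 | 4-bromo-3-methoxyphenol | COc1cc(O)ccc1Br | starting material
2 | 1-bromo-2-methoxy-4-(methoxymethoxy)benzene | COCOc1ccc(Br)c(OC)c1 | intermediate
3 | 1-bromo-3-methylbut-2-ene (prenyl bromide) | CC(C)=CCBr | starting material
4 | [3-bromo-2-methoxy-6-(methoxymethoxy)phenyl]lithium | COCOc1ccc(Br)c(OC)c1[Li] | intermediate
5 | 1-bromo-2-methoxy-4-(methoxymethoxy)-3-(3-methylbut-2-en-1-yl)benzene | COCOc1ccc(Br)c(OC)c1CC=C(C)C | intermediate
6 | 4-iodophenol | Oc1ccc(I)cc1 | starting material
7 | 1-iodo-4-(methoxymethoxy)benzene | COCOc1ccc(I)cc1 | intermediate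
8 | propiolic acid | C#CC(=O)O | starting material
9 | 3-[4-(methoxymethoxy)phenyl]prop-2-ynoic acid | COCOc1ccc(cc1)C#CC(=O)O | intermediate
10 | N-methoxy-3-[4-(methoxymethoxy)phenyl]-N-methylprop-2-ynamide | COCOc1ccc(cc1)C#CC(=O)N(C)OC | intermediate
11 | [2-methoxy-4-(methoxymethoxy)-3-(3-methylbut-2-en-1-yl)phenyl]lithium | [Li]c1ccc(OCOC)c(CC=C(C)C)c1OC | intermediate
12 | lithium 1-[methoxy(methyl)amino]-1-[2-methoxy-4-(methoxymethoxy)-3-(3-methylbut-2-en-1-yl)phenyl]-3-[4-(methoxymethoxy)phenyl]prop-2-yn-1-olate (racemic chelate) | COCOc1ccc(cc1)C#CC(O[Li])(N(C)OC)c1ccc(OCOC)c(CC=C(C)C)c1OC | intermediate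
13 | 1-[2-methoxy-4-(methoxymethoxy)-3-(3-methylbut-2-en-1-yl)phenyl]-3-[4-(methoxymethoxy)phenyl]prop-2-yn-1-one | COCOc1ccc(cc1)C#CC(=O)c1ccc(OCOC)c(CC=C(C)C)c1OC | intermediate
14 | (E)-3-(diethylamino)-1-[2-methoxy-4-(methoxymethoxy)-3-(3-methylbut-2-en-1-yl)phenyl]-3-[4-(methoxymethoxy)phenyl]prop-2-en-1-one | COCOc1ccc(cc1)/C(N(CC)CC)=C\C(=O)c1ccc(OCOC)c(CC=C(C)C)c1OC | intermediate
15 | 1-[2-methoxy-4-(methoxymethoxy)-3-(3-methylbut-2-en-1-yl)phenyl]-3-[4-(methoxymethoxy)phenyl]propane-1,3-dione | COCOc1ccc(cc1)C(=O)CC(=O)c1ccc(OCOC)c(CC=C(C)C)c1OC | intermediate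
16 | 1-[4-hydroxy-2-methoxy-3-(3-methylbut-2-en-1-yl)phenyl]-3-(4-hydroxyphenyl)propane-1,3-dione | COc1c(C(=O)CC(=O)c2ccc(O)cc2)ccc(O)c1CC=C(C)C | target

**Step count and risks**

Total steps: 7. Longest linear sequence: 5 steps (steps 3, 4, 5, 6, 7 from 4-iodophenol 6); the ring A branch is 4 steps (1, 2, 6, 7).

Steps most likely to fail:

Step 2. What may go wrong: deprotonation next to bromine instead of between the two oxygens, followed by loss of lithium bromide to an aryne, or attack of the aryl anion at the tertiary end of prenyl bromide. Fallback: the same aryllithium 4 is made by bromine–lithium exchange instead of deprotonation. The sequence sets out from prenyl bromide 3 and, in place of 1, from its commercial isomer 2-bromo-3-methoxyphenol F1. Para-bromination (Bu4NBr3, CH2Cl2–MeOH, 0 °C) should give 2,4-dibromo-3-methoxyphenol F2, and MOM protection (NaH, MOMCl) should give 1,3-dibromo-2-methoxy-4-(methoxymethoxy)benzene F3. One equivalent of n-BuLi (THF, −78 °C) should exchange the bromine flanked by both oxygens, because that aryl anion is stabilised by two alkoxy groups. This gives 4, which is prenylated with 3 as in step 2, and the route is rejoined at 5.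

Step 6. What may go wrong: slow acyl substitution by the ortho-substituted aryllithium, which leaves time for proton transfer from the benzylic and allylic CH2 of the prenyl group or for addition to the triple bond. Fallback: carbonyl addition at the aldehyde level followed by oxidation. It sets out from 10 and 5: DIBAL-H (THF, −78 °C) should reduce 10 to 3-[4-(methoxymethoxy)phenyl]prop-2-ynal F4. Aryllithium 11, made from 5 as in step 6, should add to F4 rapidly to give 1-[2-methoxy-4-(methoxymethoxy)-3-(3-methylbut-2-en-1-yl)phenyl]-3-[4-(methoxymethoxy)phenyl]prop-2-yn-1-ol F5. MnO2 (CH2Cl2, rt) should oxidise this benzylic and propargylic alcohol, and the route is rejoined at 13.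

Step 4. What may go wrong: loss of CO2 from the arylpropiolate on palladium, followed by a second coupling to the symmetrical diarylalkyne, or oxidative dimerisation of the alkyne. Fallback: the carboxyl-level carbon is introduced after the coupling instead of with it. It sets out from 7: Sonogashira coupling with ethynyltrimethylsilane (Pd(PPh3)2Cl2, CuI, Et3N, rt) should give {[4-(methoxymethoxy)phenyl]ethynyl}trimethylsilane F6, and K2CO3 in MeOH should give 1-ethynyl-4-(methoxymethoxy)benzene F7. Deprotonation with n-BuLi (THF, −78 °C) and acylation with N-methoxy-N-methylcarbamoyl chloride should give the amide directly, so the route is rejoined at 10 and compound 9 is bypassed.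

**Further compounds**

F1 | step 2 | 2-bromo-3-methoxyphenol | COc1cccc(O)c1Br
F2 | step 2 | 2,4-dibromo-3-methoxyphenol | COc1c(Br)ccc(O)c1Br
F3 | step 2 | 1,3-dibromo-2-methoxy-4-(methoxymethoxy)benzene | COCOc1ccc(Br)c(OC)c1Br
F4 | step 6 | 3-[4-(methoxymethoxy)phenyl]prop-2-ynal | COCOc1ccc(cc1)C#CC=O
F5 | step 6 | 1-[2-methoxy-4-(methoxymethoxy)-3-(3-methylbut-2-en-1-yl)phenyl]-3-[4-(methoxymethoxy)phenyl]prop-2-yn-1-ol | COCOc1ccc(cc1)C#CC(O)c1ccc(OCOC)c(CC=C(C)C)c1OC
F6 | step 4 | {[4-(methoxymethoxy)phenyl]ethynyl}trimethylsilane | COCOc1ccc(cc1)C#C[Si](C)(C)C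
F7 | step 4 | 1-ethynyl-4-(methoxymethoxy)benzene | COCOc1ccc(cc1)C#C
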